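Numbering used throughout: isoflavan numbering (O1, C2, C3, C4, C4a, C5–C8, C8a; ring B primed). Abbreviations in names: TBS = tert-butyldimethylsilyl, TIPS = tri(propan-2-yl)silyl, MOM = methoxymethyl, prenyl = 3-methylbut-2-en-1-yl.

## The problem

Compound 25 is a (3R)-isoflavan: benzene ring A is fused to the dihydropyran ring C (O1, C2, C3, C4), and C3 carries the resorcinol ring B. Ring A is pentasubstituted, with O1 on C8a, a formyl group on C8, a free hydroxyl on C7, hydrogen on C6 and a methoxy group on C5. Three oxygen functions must therefore be told apart, and the one-carbon unit must sit on C8 and not on C6. Ring B has hydroxyls on C2' and C4' and a prenyl group between them on C3', the most hindered position of that ring. C3 is the only stereocentre and nothing in the molecule can relay chirality to it, so it must be set by a catalyst or an auxiliary. It is configurationally safe only once C2 is a saturated CH2 group, because with C2 at the aldehyde or lactol level C3 is an enolisable α-aryl carbon. The prenyl alkene flanked by two phenols will not survive hydrogenolysis, strong protic or Lewis acid (closure to a 2,2-dimethylchroman) or electrophilic oxidants, and the salicylaldehyde and free resorcinol call for a mild last step. The feature that opens the way is that O1–C8a–C4a–C4 is the skeleton of an ortho-quinone methide of ring A (C8a the carbonyl carbon, C4 the exocyclic methylene), while C2–C3 with ring B attached is an arylacetaldehyde with C3 as α-carbon and C2 as carbonyl carbon.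

## Retrosynthesis

**Protecting groups and the C8 oxidation level (25 ⇐ 24 ⇐ 23 ⇐ 22).** No skeletal bond is cut. The three phenols are revealed last from silyl ethers, because fluoride is the one deprotection that leaves a prenyl group between two phenols untouched; acetals would need acid and benzyl ethers hydrogen. The aldehyde of 24 is traced through alcohol 23 to the methyl ester of 22. The ester is the C8 carbon of the starting benzoate, so its position is never in doubt, whereas a late formylation would have to choose between C6 and C8. The forward steps must reduce a hindered benzoate without touching aryl silyl ethers and oxidise a benzylic alcohol without touching the alkene.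

**O1–C2 (22 ⇐ 21 ⇐ 20).** The ether bond O1–C2 is cut to give phenol–alcohol 21, which is the reduced form of lactol 20. Direct ionic deoxygenation of 20 would be one step shorter. It would pass through an oxocarbenium ion that can lose the C3 proton, and it needs an acid that attacks the prenyl group. Hydride reduction followed by a redox-neutral dehydrative closure keeps C3 and the alkene safe. The closure must take the C8a phenol, which is hydrogen-bonded to the ester, onto a primary carbon.

**C3–C4 and O1–C2 at the hemiacetal level (20 ⇐ 5 + 16).** This is the central cut. It divides the molecule into two halves of similar size, each an aromatic ring with all its substituents in place: sulfone 5, a latent ortho-quinone methide of ring A, and arylacetaldehyde 16. The neighbouring cuts are weaker. A C3–C1' cut would need a doubly ortho-substituted ring B nucleophile. A C4–C4a ring closure by aromatic substitution would not distinguish the two free positions of a phloroglucinol-type ring. Reduction of an isoflavene or isoflavone is barred by the prenyl group. The forward reaction must add the aldehyde α-carbon to the methide carbon on one enantiotopic face only; C4 carries two hydrogens, so no second centre of consequence arises.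

**Ring A piece (5 ⇐ 4 ⇐ 2 ⇐ 1).** The O–Si bond of 5 is cut to diol 4. The C4a–C4 and C4–S bonds of 4 are cut together to the symmetrical dihydroxybenzoate 2, a one-carbon aldehyde and a sulfinate salt. The symmetry of 2 means that only mono- against bis-substitution has to be controlled. The O-methyl bond of 2 leads to commercial triol 1, whose 4-hydroxyl is the only one not chelated to the ester. The forward silylation must select the hydroxyl remote from the new benzylic group, so that the free phenol of 5 is the one ortho to it.

**Ring B piece, oxidation level and protecting groups (16 ⇐ 15 ⇐ 14 ⇐ 13 ⇐ 12).** Aldehyde 16 is made last from alcohol 15 by a neutral oxidation, because arylacetaldehydes do not keep. The silyl ethers of 15 cannot be carried through aryllithium chemistry: a lithium ortho to a silyloxy group invites O-to-C silyl migration, and silyl ethers do not direct metalation. The C–C bonds are therefore made on the MOM acetal 12. The acetals are removed at the stage of the simple achiral triol 13, where dilute acid can be used, and silyl groups are put on through tris-ether 14 with selective release of the primary alcohol.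

**Ring B piece, carbon skeleton (12 ⇐ 10 ⇐ 7 + 8 ⇐ 6).** The C1'–CH2 bond of 12 is cut to the aryllithium from bromide 10 and a two-carbon epoxide. The C3'–prenyl bond of 10 is cut to bromide 7 and prenyl bromide 8. The position between the two acetal oxygens of 7 is the most acidic on the ring, and the bromine of commercial 6 marks C1' for the later halogen–lithium exchange. The order matters: deprotonation comes before the prenyl group is present, so its benzylic–allylic CH2 cannot compete, and the exchange at low temperature is faster than any deprotonation.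

## Roads not taken

**Alternative 1:** The cut runs through ring B (C1'–C6' and C3'–C4'). Ring B is traced to an acrylic ester and methyl ketone A2, a 3-(2-oxopropyl)chroman that already holds rings A and C and the C3 centre. In the forward step the enolate of A2 would add through its methylene carbon to the acrylic ester, and the methyl-side enolate would then close on the ester (Michael addition, then Claisen condensation) to give cyclohexane-1,3-dione A1. C-prenylation between the carbonyl groups and dehydrogenation would complete ring B.
- Merit: the carbon between the two carbonyls is the only doubly activated position, so the prenyl group lands on C3' without directing groups, lithiation or exchange of protecting groups, and no sensitive arylacetaldehyde is needed. Here this road is better than the chosen plan, which spends steps 4 to 9 on exactly this.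
- Weak points: the Michael donor must be the more substituted enolate of an unsymmetrical ketone, and O-prenylation competes with C-prenylation. Above all, the dione must be dehydrogenated to a resorcinol with the prenyl alkene present. Halogenation–elimination, high-valent metal oxidants and hot palladium catalysts all threaten a trisubstituted alkene or the new resorcinol. C3 is not addressed, so A2 would need its own asymmetric step, and the acetal on O7 brings back an acidic last step.
- Comparison: the chosen plan buys both rings aromatic, applies no oxidant stronger than an alcohol-to-aldehyde reagent near the alkene, and sets C3 in the step that forms ring C.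

**Alternative 2:** The cut is C4a–C8a and C7–C8, so ring A itself is built. In precursor A4 a 2-silyloxy-4-methoxyfuran is tethered through C4–C3–C2–O1 to a β-alkoxyacrylate. An intramolecular Diels–Alder reaction would give an oxa-bridged adduct that loses silanol and water to the phenol ester A3, forming rings A and C together.
- Merit: the substitution pattern of ring A (ester on C8, hydroxyl on C7, methoxy on C5) is written into the components. No aromatic substitution has to be steered and the C7 hydroxyl emerges free and differentiated. In this respect it is better than the chosen plan, which must control mono-substitution in step 2 and site-selective silylation in step 3.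
- Weak points: diene and dienophile are both electron-rich, since the β-alkoxy group deactivates the acrylate, so the cycloaddition is poorly matched. 5-Alkyl-2-silyloxyfurans are fragile and tend to react as vinylogous enol ethers, not as dienes. C3 must be set beforehand in the open chain of A4, which needs an asymmetric step and stepwise differentiation of a 2-arylpropane-1,3-diyl unit. A3 also has a free phenol beside the ester, which invites over-reduction through a quinone methide when the ester is reduced.
- Comparison: the chosen plan reaches its ring A component from benzoate 1 in three steps and has a key step of a known reaction type that also creates the stereocentre.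

**Alternative 3:** The cut is O1–C8a and the C8–CHO bond. Precursor A6 is a 3-(2-fluoroaryl)-2-arylpropan-1-ol. With excess strong base the alkoxide forms, C8 (between fluorine and the acetal oxygen) is lithiated, LiF is lost to give the C8–C8a aryne, the tethered alkoxide adds at C8a to close ring C, and the C8 aryllithium is trapped by a formamide to give tris-acetal A5.
- Merit: ring closure and formylation happen in one operation, and the aryne dictates the position of the formyl group. No ester is carried, so the reduction and oxidation of steps 14 and 15 disappear. In step count at the end it is better than the chosen plan.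
- Weak points: an excess of alkyllithium or amide base meets a benzylic–allylic CH2 flanked by two directing acetals and a ring B C–H ortho to an acetal, so competing metalation is likely. The directing group on O7 makes the product the tris-acetal A5, whose deprotection needs the protic acid that closes the prenyl group onto a phenol. C3 must again be set earlier in A6 by a separate asymmetric step.
- Comparison: the chosen plan pays two redox steps and an exchange of protecting groups, but from step 10 on its conditions are weakly basic, neutral or buffered, its last step is a fluoride desilylation, and the stereocentre is made in the ring-forming step.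

Key step: step 11

Remark: the sense of induction in step 11 is assigned from the face-shielding model for enamines of 2-[diaryl(silyloxy)methyl]pyrrolidines; on this model the (R)-amine leads to 3R.

## Steps

Step 1
Reactants: 1 methyl 2,4,6-trihydroxybenzoate
Product: 2 methyl 2,6-dihydroxy-4-methoxybenzoate
Conditions: Me2SO4 (1.0 equiv), K2CO3 (1.1 equiv), acetone, rt
Reagents that add atoms: dimethyl sulfate, COS(=O)(=O)OC
Why: Williamson O-methylation; the 4-hydroxyl is the most acidic and the only one not hydrogen-bonded to the ester, so one equivalent of the alkylating agent should be taken up there.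

Step 2
Reactants: 2 methyl 2,6-dihydroxy-4-methoxybenzoate
Product: 4 methyl 2,6-dihydroxy-4-methoxy-3-{[(4-methylphenyl)sulfonyl]methyl}benzoate, via benzylic alcohol 3 (not isolated)
Conditions: aq. HCHO (1.0 equiv), 4-MeC6H4SO2Na (2 equiv), HCO2H/H2O, rt to 40 °C
Reagents that add atoms: formaldehyde, C=O; sodium 4-methylbenzenesulfinate, Cc1ccc(S(=O)[O-])cc1.[Na+]
Why: Mannich-type three-component sulfonylmethylation of an activated phenol: hydroxymethylation ortho to a hydroxyl gives 3, whose benzylic hydroxyl is exchanged under acid for sulfinate bound through sulfur. C3 and C5 of 2 are equivalent, so only mono- against bis-substitution has to be held, by limiting formaldehyde and using excess sulfinate.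

Step 3
Reactants: 4 methyl 2,6-dihydroxy-4-methoxy-3-{[(4-methylphenyl)sulfonyl]methyl}benzoate
Product: 5 methyl 2-hydroxy-4-methoxy-3-{[(4-methylphenyl)sulfonyl]methyl}-6-(TIPS-oxy)benzoate
Conditions: iPr3SiOTf (1.05 equiv), 2,6-lutidine (1.5 equiv), CH2Cl2, −78 to 0 °C
Reagents that add atoms: tri(propan-2-yl)silyl trifluoromethanesulfonate, CC(C)[Si](C(C)C)(C(C)C)OS(=O)(=O)C(F)(F)F
Why: Site-selective silylation: the 6-hydroxyl has one ortho neighbour, whereas the 2-hydroxyl is flanked by the ester and the sulfonylmethyl group, so the bulky silyl triflate should take the former. The hindered weak base is meant to avoid loss of sulfinate from the phenoxide.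

Step 4
Reactants: 6 4-bromobenzene-1,3-diol
Product: 7 1-bromo-2,4-bis(methoxymethoxy)benzene
Conditions: MOMCl (2.5 equiv), iPr2NEt (3 equiv), CH2Cl2, 0 °C to rt
Reagents that add atoms: chloromethyl methyl ether, COCCl
Why: Standard O-alkylation of phenols to acetals; the MOM ethers direct and stabilise the aryllithiums of steps 5 and 6.

Step 5
Reactants: 7 1-bromo-2,4-bis(methoxymethoxy)benzene; 8 1-bromo-3-methylbut-2-ene
Product: 10 1-bromo-2,4-bis(methoxymethoxy)-3-prenylbenzene, via aryllithium 9 (not isolated)
Conditions: LiN(iPr)2 (1.1 equiv), THF, −78 °C; then CuBr·SMe2 (10 mol %), 8 (1.3 equiv), −78 to 0 °C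
Reagents that add atoms: none
Why: Directed ortho-metalation at the carbon flanked by both acetal oxygens, the most acidic and doubly coordinated site; the amide base leaves the C–Br bond alone, and lithium meta to bromine cannot give an aryne. Copper-catalysed allylic substitution then occurs at the unhindered primary carbon of 8.

Step 6
Reactants: 10 1-bromo-2,4-bis(methoxymethoxy)-3-prenylbenzene
Product: 12 2-[2,4-bis(methoxymethoxy)-3-prenylphenyl]ethan-1-ol, via aryllithium 11 (not isolated)
Conditions: n-BuLi (1.05 equiv), THF, −78 °C; ethylene oxide (5 equiv), −78 to 0 °C; H2O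
Reagents that add atoms: ethylene oxide, C1CO1
Why: Bromine–lithium exchange at −78 °C is faster than deprotonation of the benzylic–allylic CH2 and gives an aryllithium chelated by the ortho acetal. This opens the epoxide by SN2 attack to the 2-arylethanol.

Step 7
Reactants: 12 2-[2,4-bis(methoxymethoxy)-3-prenylphenyl]ethan-1-ol
Product: 13 4-(2-hydroxyethyl)-2-prenylbenzene-1,3-diol
Conditions: HCl (0.3 M) in MeOH, rt
Reagents that add atoms: none
Why: Acid-catalysed acetal exchange with methanol releases both phenols; dilute acid at room temperature is chosen so that acetal cleavage outruns addition of a phenol across the prenyl alkene.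

Step 8
Reactants: 13 4-(2-hydroxyethyl)-2-prenylbenzene-1,3-diol
Product: 14 tert-butyl{2-[2,4-bis(TBS-oxy)-3-prenylphenyl]ethoxy}dimethylsilane (tris-TBS ether of 13)
Conditions: tBuMe2SiOTf (3.5 equiv), 2,6-lutidine (5 equiv), CH2Cl2, 0 °C to rt
Reagents that add atoms: tert-butyldimethylsilyl trifluoromethanesulfonate, CC(C)(C)[Si](C)(C)OS(=O)(=O)C(F)(F)F
Why: Exhaustive silylation with the silyl triflate, which also reaches the doubly ortho-substituted 2'-hydroxyl. All three hydroxyls are silylated because the hindered phenols cannot be silylated in preference to the primary alcohol.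

Step 9
Reactants: 14 tris-TBS ether of 13
Product: 15 2-[2,4-bis(TBS-oxy)-3-prenylphenyl]ethan-1-ol
Conditions: pyridinium 4-toluenesulfonate (0.2 equiv), MeOH/CH2Cl2, rt
Reagents that add atoms: none
Why: Acid-catalysed methanolysis cleaves a primary alkyl silyl ether far faster than hindered aryl silyl ethers, whose oxygen is less basic, so only the side-chain alcohol should be released.

Step 10
Reactants: 15 2-[2,4-bis(TBS-oxy)-3-prenylphenyl]ethan-1-ol
Product: 16 2-[2,4-bis(TBS-oxy)-3-prenylphenyl]acetaldehyde
Conditions: Dess–Martin periodinane (1.2 equiv), NaHCO3, CH2Cl2, 0 °C to rt; used at once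
Reagents that add atoms: none
Why: Dess–Martin oxidation gives the enolisable arylacetaldehyde under buffered, non-aqueous conditions without over-oxidation and without touching the alkene or the silyl ethers.

Step 11
Reactants: 5 methyl 2-hydroxy-4-methoxy-3-{[(4-methylphenyl)sulfonyl]methyl}-6-(TIPS-oxy)benzoate; 16 2-[2,4-bis(TBS-oxy)-3-prenylphenyl]acetaldehyde
Product: 20 methyl (3R)-3-[2,4-bis(TBS-oxy)-3-prenylphenyl]-2-hydroxy-5-methoxy-7-(TIPS-oxy)-3,4-dihydro-2H-chromene-8-carboxylate (both C2 epimers), via ortho-quinone methide 17 (not isolated), via enamine 18 (not isolated), via hydroxy aldehyde 19 (not isolated)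
Conditions: (R)-α,α-diphenylprolinol trimethylsilyl ether (20 mol %), Na2CO3 (1.5 equiv), CH2Cl2/H2O, 0 °C; 5 (1.2 equiv), 16 (1.0 equiv); crude 20 taken directly into step 12
Reagents that add atoms: none
Why: Na2CO3 deprotonates the C8a phenol of 5, which the ortho ester makes acidic, and loss of 4-methylbenzenesulfinate releases ortho-quinone methide 17 at low stationary concentration while 16 condenses with the amine to the (E)-enamine 18. The enamine α-carbon (C3) adds to the exocyclic methylene carbon (C4) of 17 and ring A rearomatises; hydrolysis of the iminium ion frees hydroxy aldehyde 19 and the catalyst. Ring C then closes by 6-exo-trig addition of the C8a hydroxyl to the aldehyde carbon (O1–C2), giving lactol 20 as a C2 mixture that is of no consequence. The closest known reaction type is the secondary-amine-catalysed formal [4+2] annulation of enolisable aldehydes with ortho-quinone methides released from 2-(sulfonylmethyl)phenols, which gives chroman-2-ols. C3 is set by the catalyst: its diphenyl(silyloxy)methyl group shields one face of the s-trans (E)-enamine, and with the (R)-amine the open face is the one that leads to 3R. Only enantiofacial selectivity is needed, because C4 bears two hydrogens. The C8 ester makes 17 electrophilic enough for addition to outrun oligomerisation. The 2'-silyloxy group and the bulky amine slow self-aldol of 16 and re-enolisation of the α-branched product, which is reduced at once.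

Step 12
Reactants: 20 lactol (both C2 epimers)
Product: 21 methyl 3-{(2R)-2-[2,4-bis(TBS-oxy)-3-prenylphenyl]-3-hydroxypropyl}-2-hydroxy-4-methoxy-6-(TIPS-oxy)benzoate
Conditions: NaBH4 (2 equiv), THF/EtOH, 0 °C
Reagents that add atoms: none
Why: The lactol is in equilibrium with hydroxy aldehyde 19, which borohydride reduces; this removes the enolisable carbonyl and fixes C3. The hindered, chelated methyl benzoate is not reduced by NaBH4 at 0 °C.

Step 13
Reactants: 21 phenol–alcohol
Product: 22 methyl (3R)-3-[2,4-bis(TBS-oxy)-3-prenylphenyl]-5-methoxy-7-(TIPS-oxy)-3,4-dihydro-2H-chromene-8-carboxylate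
Conditions: PPh3 (1.5 equiv), diisopropyl azodicarboxylate (1.5 equiv), THF, 0 °C to rt
Reagents that add atoms: none
Why: Intramolecular Mitsunobu etherification: the salicylate-type phenol is acidic enough to serve as the pronucleophile and closes ring C by 6-exo-tet displacement at the activated primary carbon. C3 is not a reacting centre and keeps its configuration.

Step 14
Reactants: 22 chroman ester
Product: 23 {(3R)-3-[2,4-bis(TBS-oxy)-3-prenylphenyl]-5-methoxy-7-(TIPS-oxy)-3,4-dihydro-2H-chromen-8-yl}methanol
Conditions: iBu2AlH (3 equiv), CH2Cl2, −78 to 0 °C; aq. potassium sodium tartrate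
Reagents that add atoms: none
Why: Hydride reduction of the ester to the primary benzylic alcohol; aryl silyl ethers and the trisubstituted alkene are inert to iBu2AlH at these temperatures, and the silyl group on O7 prevents quinone-methide over-reduction to a methyl group.

Step 15
Reactants: 23 benzylic alcohol
Product: 24 (3R)-3-[2,4-bis(TBS-oxy)-3-prenylphenyl]-5-methoxy-7-(TIPS-oxy)-3,4-dihydro-2H-chromene-8-carbaldehyde
Conditions: MnO2 (activated, 15 equiv), CH2Cl2, rt
Reagents that add atoms: none
Why: MnO2 oxidises electron-rich benzylic alcohols selectively to aldehydes and stops there; the isolated alkene and the silyl ethers are untouched.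

Step 16
Reactants: 24 silylated aldehyde
Product: 25 (3R)-3-[2,4-dihydroxy-3-prenylphenyl]-7-hydroxy-5-methoxy-3,4-dihydro-2H-chromene-8-carbaldehyde (target)
Conditions: Bu4NF (3.5 equiv), AcOH (3.5 equiv), THF, 0 °C
Reagents that add atoms: none
Why: Fluoride cleaves all three aryl silyl ethers, phenoxides being good leaving groups from silicon. The acetic acid buffer keeps the salicylaldehyde and the resorcinol from strong base, and no acid able to close the prenyl group onto a phenol is present.

## Compound list

1 | methyl 2,4,6-trihydroxybenzoate | COC(=O)c1c(O)cc(O)cc1O | starting material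
2 | methyl 2,6-dihydroxy-4-methoxybenzoate | COC(=O)c1c(O)cc(OC)cc1O | intermediate
3 | methyl 2,6-dihydroxy-3-(hydroxymethyl)-4-methoxybenzoate | COc1cc(O)c(C(=O)OC)c(O)c1CO | intermediate (not isolated)
4 | methyl 2,6-dihydroxy-4-methoxy-3-{[(4-methylphenyl)sulfonyl]methyl}benzoate | COc1cc(O)c(C(=O)OC)c(O)c1CS(=O)(=O)c1ccc(C)cc1 | intermediate
5 | methyl 2-hydroxy-4-methoxy-3-{[(4-methylphenyl)sulfonyl]methyl}-6-(TIPS-oxy)benzoate | COc1cc(O[Si](C(C)C)(C(C)C)C(C)C)c(C(=O)OC)c(O)c1CS(=O)(=O)c1ccc(C)cc1 | intermediate
6 | 4-bromobenzene-1,3-diol | Oc1ccc(Br)c(O)c1 | starting material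
7 | 1-bromo-2,4-bis(methoxymethoxy)benzene | COCOc1ccc(Br)c(OCOC)c1 | intermediate
8 | 1-bromo-3-methylbut-2-ene | CC(C)=CCBr | starting material
9 | [3-bromo-2,6-bis(methoxymethoxy)phenyl]lithium | [Li]c1c(OCOC)ccc(Br)c1OCOC | intermediate (not isolated)
10 | 1-bromo-2,4-bis(methoxymethoxy)-3-prenylbenzene | COCOc1ccc(Br)c(OCOC)c1CC=C(C)C | intermediate
11 | [2,4-bis(methoxymethoxy)-3-prenylphenyl]lithium | [Li]c1ccc(OCOC)c(CC=C(C)C)c1OCOC | intermediate (not isolated)
12 | 2-[2,4-bis(methoxymethoxy)-3-prenylphenyl]ethan-1-ol | OCCc1ccc(OCOC)c(CC=C(C)C)c1OCOC | intermediate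
13 | 4-(2-hydroxyethyl)-2-prenylbenzene-1,3-diol | OCCc1ccc(O)c(CC=C(C)C)c1O | intermediate
14 | tert-butyl{2-[2,4-bis(TBS-oxy)-3-prenylphenyl]ethoxy}dimethylsilane | CC(C)=CCc1c(O[Si](C)(C)C(C)(C)C)ccc(CCO[Si](C)(C)C(C)(C)C)c1O[Si](C)(C)C(C)(C)C | intermediate
15 | 2-[2,4-bis(TBS-oxy)-3-prenylphenyl]ethan-1-ol | OCCc1ccc(O[Si](C)(C)C(C)(C)C)c(CC=C(C)C)c1O[Si](C)(C)C(C)(C)C | intermediate
16 | 2-[2,4-bis(TBS-oxy)-3-prenylphenyl]acetaldehyde | O=CCc1ccc(O[Si](C)(C)C(C)(C)C)c(CC=C(C)C)c1O[Si](C)(C)C(C)(C)C | intermediate
17 | methyl 4-methoxy-5-methylidene-6-oxo-2-(TIPS-oxy)cyclohexa-1,3-diene-1-carboxylate | C=C1C(OC)=CC(O[Si](C(C)C)(C(C)C)C(C)C)=C(C(=O)OC)C1=O | intermediate (not isolated)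
18 | (2R)-1-{(E)-2-[2,4-bis(TBS-oxy)-3-prenylphenyl]ethenyl}-2-[diphenyl(trimethylsilyloxy)methyl]pyrrolidine | C[Si](C)(C)OC(c1ccccc1)(c1ccccc1)[C@H]1CCCN1/C=C/c1ccc(O[Si](C)(C)C(C)(C)C)c(CC=C(C)C)c1O[Si](C)(C)C(C)(C)C | intermediate (not isolated)
19 | methyl 3-{(2R)-2-[2,4-bis(TBS-oxy)-3-prenylphenyl]-3-oxopropyl}-2-hydroxy-4-methoxy-6-(TIPS-oxy)benzoate | COc1cc(O[Si](C(C)C)(C(C)C)C(C)C)c(C(=O)OC)c(O)c1C[C@H](c1ccc(O[Si](C)(C)C(C)(C)C)c(CC=C(C)C)c1O[Si](C)(C)C(C)(C)C)C=O | intermediate (not isolated)
20 | methyl (3R)-3-[2,4-bis(TBS-oxy)-3-prenylphenyl]-2-hydroxy-5-methoxy-7-(TIPS-oxy)-3,4-dihydro-2H-chromene-8-carboxylate (both C2 epimers) | COc1cc(O[Si](C(C)C)(C(C)C)C(C)C)c(C(=O)OC)c2c1C[C@H](c1ccc(O[Si](C)(C)C(C)(C)C)c(CC=C(C)C)c1O[Si](C)(C)C(C)(C)C)C(O)O2 | intermediate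
21 | methyl 3-{(2R)-2-[2,4-bis(TBS-oxy)-3-prenylphenyl]-3-hydroxypropyl}-2-hydroxy-4-methoxy-6-(TIPS-oxy)benzoate | COc1cc(O[Si](C(C)C)(C(C)C)C(C)C)c(C(=O)OC)c(O)c1C[C@H](c1ccc(O[Si](C)(C)C(C)(C)C)c(CC=C(C)C)c1O[Si](C)(C)C(C)(C)C)CO | intermediate
22 | methyl (3R)-3-[2,4-bis(TBS-oxy)-3-prenylphenyl]-5-methoxy-7-(TIPS-oxy)-3,4-dihydro-2H-chromene-8-carboxylate | COc1cc(O[Si](C(C)C)(C(C)C)C(C)C)c(C(=O)OC)c2c1C[C@H](c1ccc(O[Si](C)(C)C(C)(C)C)c(CC=C(C)C)c1O[Si](C)(C)C(C)(C)C)CO2 | intermediate
23 | {(3R)-3-[2,4-bis(TBS-oxy)-3-prenylphenyl]-5-methoxy-7-(TIPS-oxy)-3,4-dihydro-2H-chromen-8-yl}methanol | COc1cc(O[Si](C(C)C)(C(C)C)C(C)C)c(CO)c2c1C[C@H](c1ccc(O[Si](C)(C)C(C)(C)C)c(CC=C(C)C)c1O[Si](C)(C)C(C)(C)C)CO2 | intermediate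
24 | (3R)-3-[2,4-bis(TBS-oxy)-3-prenylphenyl]-5-methoxy-7-(TIPS-oxy)-3,4-dihydro-2H-chromene-8-carbaldehyde | COc1cc(O[Si](C(C)C)(C(C)C)C(C)C)c(C=O)c2c1C[C@H](c1ccc(O[Si](C)(C)C(C)(C)C)c(CC=C(C)C)c1O[Si](C)(C)C(C)(C)C)CO2 | intermediate
25 | (3R)-3-[2,4-dihydroxy-3-prenylphenyl]-7-hydroxy-5-methoxy-3,4-dihydro-2H-chromene-8-carbaldehyde | COc1cc(O)c(C=O)c2c1C[C@H](c1ccc(O)c(CC=C(C)C)c1O)CO2 | target

## Step count and least certain steps

Total step count: 16. Longest linear sequence: 13 steps (steps 4 to 16, from 6); the ring A branch (steps 1 to 3) joins at step 11.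

**Step 11 (key step).** The most likely failure is loss of enantiofacial control. This can happen through a background addition of the enol or enolate of 16 to 17 that bypasses the amine, or through re-enolisation of 19 before reduction. Self-condensation of 16 and oligomerisation of 17 may accompany it. The fallback forms the same C3–C4 bond under auxiliary control, sets out from 15 and 5 and returns at 21.
- Alcohol 15 is oxidised (2,2,6,6-tetramethylpiperidin-1-oxyl, PhI(OAc)2, MeCN/H2O) to 2-[2,4-bis(TBS-oxy)-3-prenylphenyl]acetic acid F1.
- The pivalic mixed anhydride of F1 acylates lithiated (R)-4-benzyl-1,3-oxazolidin-2-one to give (4R)-4-benzyl-3-{[2,4-bis(TBS-oxy)-3-prenylphenyl]acetyl}-1,3-oxazolidin-2-one F2.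
- The sodium (Z)-enolate of F2 (NaN(SiMe3)2, THF, −78 °C) is alkylated by methide 17, released from 5 by a further equivalent of the same base. The benzyl group of the auxiliary shields one face, which should give methyl 3-{(2R)-3-[(4R)-4-benzyl-2-oxo-1,3-oxazolidin-3-yl]-2-[2,4-bis(TBS-oxy)-3-prenylphenyl]-3-oxopropyl}-2-hydroxy-4-methoxy-6-(TIPS-oxy)benzoate F3.
- NaBH4 in THF/H2O removes the auxiliary reductively and delivers diol 21; steps 13 to 16 follow unchanged.

**Step 2.** Mono-selectivity may be lost through a second sulfonylmethylation at C5, and the benzylic cation may be captured by a second arene instead of by sulfinate. The fallback sets out from 2 and returns at 3. Vilsmeier–Haack formylation (POCl3, DMF) gives methyl 3-formyl-2,6-dihydroxy-4-methoxybenzoate F4, and the formyl group deactivates the ring against a second substitution. NaBH4 reduces F4 to 3, which is now isolated and exchanged with 4-MeC6H4SO2Na in HCO2H to give 4.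

**Step 3.** Base-induced loss of sulfinate from 4 may compete with silylation; the 2-hydroxyl can expel it through an ortho-quinone methide and the 6-hydroxyl through a para-quinone methide. Silylation at the wrong hydroxyl is the second risk. The fallback reverses the order, sets out from 2 and returns at 5.
- iPr3SiOTf and 2,6-lutidine give methyl 2-hydroxy-4-methoxy-6-(TIPS-oxy)benzoate F5.
- Magnesium-mediated ortho-formylation (MgCl2, Et3N, paraformaldehyde, MeCN, reflux) attacks the only free position ortho to the remaining phenol and gives methyl 3-formyl-2-hydroxy-4-methoxy-6-(TIPS-oxy)benzoate F6.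
- NaBH4 gives methyl 2-hydroxy-3-(hydroxymethyl)-4-methoxy-6-(TIPS-oxy)benzoate F7.
- 4-Methylbenzenesulfinic acid in CH2Cl2 exchanges the benzylic hydroxyl and gives 5.

**Step 7.** As the acetals are cleaved, acid may add a freed phenol across the prenyl alkene (closure to a 2,2-dimethylchroman) or hydrate the alkene. The fallback uses acetals that leave under much weaker acid, sets out from 6 and returns at 13.
- Ethyl vinyl ether and pyridinium 4-toluenesulfonate give 1-bromo-2,4-bis(1-ethoxyethoxy)benzene F8 (mixture of diastereomers).
- LiN(iPr)2, then 8 with catalytic CuBr·SMe2, give 1-bromo-2,4-bis(1-ethoxyethoxy)-3-prenylbenzene F9.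
- n-BuLi, then ethylene oxide, give 2-[2,4-bis(1-ethoxyethoxy)-3-prenylphenyl]ethan-1-ol F10.
- Pyridinium 4-toluenesulfonate in EtOH at rt releases 13 under conditions too weak to protonate the alkene.

## Further compounds

F1 | step 11 | 2-[2,4-bis(TBS-oxy)-3-prenylphenyl]acetic acid | OC(=O)Cc1ccc(O[Si](C)(C)C(C)(C)C)c(CC=C(C)C)c1O[Si](C)(C)C(C)(C)C
F2 | step 11 | (4R)-4-benzyl-3-{[2,4-bis(TBS-oxy)-3-prenylphenyl]acetyl}-1,3-oxazolidin-2-one | O=C(Cc1ccc(O[Si](C)(C)C(C)(C)C)c(CC=C(C)C)c1O[Si](C)(C)C(C)(C)C)N1[C@H](Cc2ccccc2)COC1=O
F3 | step 11 | methyl 3-{(2R)-3-[(4R)-4-benzyl-2-oxo-1,3-oxazolidin-3-yl]-2-[2,4-bis(TBS-oxy)-3-prenylphenyl]-3-oxopropyl}-2-hydroxy-4-methoxy-6-(TIPS-oxy)benzoate | COc1cc(O[Si](C(C)C)(C(C)C)C(C)C)c(C(=O)OC)c(O)c1C[C@H](c1ccc(O[Si](C)(C)C(C)(C)C)c(CC=C(C)C)c1O[Si](C)(C)C(C)(C)C)C(=O)N1[C@H](Cc2ccccc2)COC1=O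
F4 | step 2 | methyl 3-formyl-2,6-dihydroxy-4-methoxybenzoate | COc1cc(O)c(C(=O)OC)c(O)c1C=O
F5 | step 3 | methyl 2-hydroxy-4-methoxy-6-(TIPS-oxy)benzoate | COc1cc(O)c(C(=O)OC)c(O[Si](C(C)C)(C(C)C)C(C)C)c1
F6 | step 3 | methyl 3-formyl-2-hydroxy-4-methoxy-6-(TIPS-oxy)benzoate | COc1cc(O[Si](C(C)C)(C(C)C)C(C)C)c(C(=O)OC)c(O)c1C=O
F7 | step 3 | methyl 2-hydroxy-3-(hydroxymethyl)-4-methoxy-6-(TIPS-oxy)benzoate | COc1cc(O[Si](C(C)C)(C(C)C)C(C)C)c(C(=O)OC)c(O)c1CO
F8 | step 7 | 1-bromo-2,4-bis(1-ethoxyethoxy)benzene (mixture of diastereomers) | CCOC(C)Oc1ccc(Br)c(OC(C)OCC)c1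
F9 | step 7 | 1-bromo-2,4-bis(1-ethoxyethoxy)-3-prenylbenzene (mixture of diastereomers) | CCOC(C)Oc1ccc(Br)c(OC(C)OCC)c1CC=C(C)C
F10 | step 7 | 2-[2,4-bis(1-ethoxyethoxy)-3-prenylphenyl]ethan-1-ol (mixture of diastereomers) | OCCc1ccc(OC(C)OCC)c(CC=C(C)C)c1OC(C)OCC
A1 | alternative 1 | methyl (3R)-3-(2,4-dioxocyclohexyl)-5-methoxy-7-(methoxymethoxy)-3,4-dihydro-2H-chromene-8-carboxylate (mixture at C1') | COc1cc(OCOC)c(C(=O)OC)c2c1C[C@H](C1CCC(=O)CC1=O)CO2
A2 | alternative 1 | methyl (3R)-5-methoxy-7-(methoxymethoxy)-3-(2-oxopropyl)-3,4-dihydro-2H-chromene-8-carboxylate | COc1cc(OCOC)c(C(=O)OC)c2c1C[C@H](CC(C)=O)CO2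
A3 | alternative 2 | methyl (3R)-3-[2,4-bis(TBS-oxy)-3-prenylphenyl]-7-hydroxy-5-methoxy-3,4-dihydro-2H-chromene-8-carboxylate | COc1cc(O)c(C(=O)OC)c2c1C[C@H](c1ccc(O[Si](C)(C)C(C)(C)C)c(CC=C(C)C)c1O[Si](C)(C)C(C)(C)C)CO2
A4 | alternative 2 | methyl (2E)-3-{(2R)-2-[2,4-bis(TBS-oxy)-3-prenylphenyl]-3-[3-methoxy-5-(TBS-oxy)furan-2-yl]propoxy}prop-2-enoate | COC(=O)/C=C/OC[C@H](Cc1oc(O[Si](C)(C)C(C)(C)C)cc1OC)c1ccc(O[Si](C)(C)C(C)(C)C)c(CC=C(C)C)c1O[Si](C)(C)C(C)(C)C
A5 | alternative 3 | (3R)-3-[2,4-bis(methoxymethoxy)-3-prenylphenyl]-5-methoxy-7-(methoxymethoxy)-3,4-dihydro-2H-chromene-8-carbaldehyde | COc1cc(OCOC)c(C=O)c2c1C[C@H](c1ccc(OCOC)c(CC=C(C)C)c1OCOC)CO2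
A6 | alternative 3 | (2R)-2-[2,4-bis(methoxymethoxy)-3-prenylphenyl]-3-[2-fluoro-6-methoxy-4-(methoxymethoxy)phenyl]propan-1-ol | COc1cc(OCOC)cc(F)c1C[C@H](c1ccc(OCOC)c(CC=C(C)C)c1OCOC)CO
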